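The mole of coupling partner charged was the unit I reckoned in, since percentages of solid substrate hid what the earlier runs shared.

| flask | solid substrate | coupling partner | remark | time |
|---|---|---|---|---|
| alder | 0.67 M | 0.90 M | run made earlier |  |
| elm | 1.5 M | 0.90 M | run made earlier |  |
| ash | 1 M | 1.4 M | run made earlier |  |
| flask | 1.0 M | 0.900 M |  | 8.0 h |

| run | time / h | target / % |
|---|---|---|
| alder | 0.500 | 23.1 |
| alder | 0.833 | 32.1 |
| alder | 1.33 | 37.6 |
| alder | 2.00 | 38.5 |
| alder | 4.00 | 38.9 |
| alder | 6.00 | 37.5 |
| alder | 10.0 | 38.8 |
| elm | 0.500 | 8.7 |
| elm | 0.833 | 13.2 |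
| elm | 1.33 | 15.7 |
| elm | 2.00 | 17.0 |
| elm | 4.00 | 11.9 |
| elm | 6.00 | 9.1 |
| elm | 10.0 | 4.1 |
| ash | 0.500 | 22.8 |
| ash | 1.00 | 33.5 |
| ash | 2.00 | 40.3 |
| ash | 5.00 | 39.8 |
| ash | 10.0 | 39.8 |

(readings scatter by 1 percentage point)

* time up to 8.0 h at which target stands highest
* the amount of target, in percent of the solid substrate charged, at that time

- the analysis behind the earlier runs scatters by 1 percentage point, standard deviation
- at the start none of the solid substrate is in solution
- a reading or a percentage of target counts all its forms, free or not

I divided the highest reading of target, in moles, by the partner charged. Alder's highest reading was 38.9% of 0.67 M at 4.00 h, elm's was 17.0% of 1.5 M at 2.00 h, and ash's was 40.3% of 1 M at 2.00 h, each a single reading with its scatter. That gave 0.290, 0.283 and 0.288, which lie within 0.00700 of each other although the substrate charges differ. Their mean is the partner yield, y = 0.287, the highest reading of target per mole of partner charged, and it carries the scatter of those readings.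

I then ran the flask slowly in my head. At first no substrate is in solution, so it has to dissolve before it can meet partner. Next comes the rise: alder's first reading, 23.1% at 0.500 h, read as a first-order approach to its plateau, gives a time constant τ = 0.555 h, so 2.00 h is 3.60 time constants. Last comes the loss: alder stayed level to 10.0 h, while elm, charged with more substrate, fell to 4.1%. The flask's 1.0 M lies between those charges, so I expected a peak near 2.00 h and a slow fall after it. Treating partner as the limiting reagent, I reckoned y times 0.900 M, which is 25.8% of the substrate charged.

The forecast gave 27% at 2 h, a little above my figure, holding that “it is partner-limited like elm”.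

The flask gave 25.1% at 2.02 h.

    solid substrate ⇌ dissolved substrate, rate k1*(cs1 - [dissolved substrate]) while solid is left; crystals form when [dissolved substrate] > cs1 (solubility = 0.610 M, k = 0.0670 min⁻¹)
    dissolved substrate + coupling partner → target (k = 0.0380 L mol⁻¹ min⁻¹)
    coupling partner → side product A (k = 0.0290 min⁻¹)
    solid product ⇌ target, rate k4*(cs4 - [target]) while solid is left; crystals form when [target] > cs4 (solubility = 26.0 mM, k = 5.70 min⁻¹)
    2 solid substrate → self-condensation product (k = 1.70 × 10⁻⁵ L mol⁻¹ min⁻¹)
    solid substrate + target → side product B (k = 0.0220 L mol⁻¹ min⁻¹)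

At 2.02 h the flask's coupling partner stood at 0.294% of the charge. The flask's own partner yield came to 0.279. Carried to the same flask charged with 0.54 M of partner, y gives 15.5%, and that flask reached 14.6%.

All runs were computed with made-up constants, and the scatter is random.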